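Remark on the chemistry: ring carbons are counted from the carboxyl-bearing carbon, C1(A)–C6(A) in the acyl ring (pentyl on C2(A), hydroxyl on C4(A), methoxy on C6(A)) and C1(B)–C6(B) in the benzoic acid ring (methoxy on C2(B), acyloxy on C4(B), pentyl on C6(B)). The precursor and product structures of the key step were checked atom by atom against the target and need no correction.

## Structural features

The target is a depside without any stereocentre: two benzene rings, each with a carboxyl carbon flanked by a methoxy group and an n-pentyl chain, are joined by an aryl ester from the carboxyl of ring A to the oxygen on C4(B). Ring A carries a free hydroxyl on C4(A); ring B carries the free carboxylic acid on C1(B). The fragile elements are the aryl ester (cleaved by hydroxide, alkoxide or alkaline peroxide), the electron-rich di-ortho-substituted benzoic acid (prone to lose carbon dioxide in warm acid) and the phenolic ring A (open to C-alkylation by carbocations). The real difficulty is not the carbon skeleton but the oxygen pattern: three phenolic oxygens of the same resorcylate type must end as methyl ether, free hydroxyl and acylated oxygen, and both ester carbonyls are shielded by two ortho substituents. Both rings are at heart the same unit, a 2-methoxy-6-pentylbenzoate with one extra oxygen para to the carboxyl carbon. In the depside lacking the C4(A) hydroxyl there are five aromatic C–H bonds, and only C4(A)–H has hydrogen on both neighbouring carbons: C3(A) lies beside the pentyl chain, C5(A) beside the methoxy group, and C3(B) and C5(B) each sit between two substituents. The key step uses this steric singularity, so that an iridium-catalysed C–H borylation followed by oxidation places the hydroxyl on C4(A) without any differentiation of ring A oxygens by protecting groups.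

## Logic of the disconnections

**13 back to 12.** The bond cut is the O–C(CH3)3 bond of a carboxylic ester on C1(B). The acid has to be masked because its proton would destroy boryl and hydride species and would interfere with the acylation. A tert-butyl group is chosen because it has no aromatic C–H bond and leaves by alkyl–oxygen fission, which does not touch the depside carbonyl. Nothing is gained in skeleton, but every earlier step becomes possible. The demand on the forward step is a cold, short acidolysis with a trap for the tert-butyl cation, since ring A of 12 is an activated phenol.

**12 back to 10 (through 11).** The bond cut is C4(A)–O. This is the one oxygen that sits on the sterically unique C–H position, so it can be added last. The gain is large: ring A of 10 is the same mono-oxygenated unit as in 4, so both halves of the molecule derive from one building block and the methoxy and hydroxyl of ring A never have to be told apart. The forward step must pick C4(A)–H out of five aromatic C–H bonds and must oxidise the C–B bond of 11 without a nucleophile that would cleave the aryl ester.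

**10 back to 4 and 8 (through 9).** The bond cut is the acyl C–O(C4(B)) bond of the depside, the only convergent cut in the molecule. It divides 10 into two pieces of almost equal size that share their origin. The forward step must acylate a phenol with an acid derivative whose carbonyl carries two ortho substituents, under a base mild enough to spare the product and the tert-butyl ester; the phenol of 8 itself is unhindered.

**8 back to 5 and 6 (through 7).** The bond cut is C4–O of the ring B phenol. The logic is the same as for ring A: in 5 the hydrogen para to the ester is the only one without an ortho neighbour. The gain is that the oxygenated ring B comes from the same deoxy ester with no separate aromatic synthesis. The demand is steric site selectivity among three ring hydrogens and an oxidation that leaves the tert-butyl ester alone.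

**5 back to 4.** The bond cut is again O–C(CH3)3, here in the forward sense of ester formation. The gain is that one acid, 4, feeds both halves. The demand is esterification of a di-ortho-substituted acid, best met by alkylating the carboxylate oxygen so that the hindered carbonyl carbon is never attacked.

**4 back to 1 and 2 (through 3).** The bond cut is the C–C bond between the benzylic carbon and the second carbon of the pentyl chain. A benzylic carbanion ortho to a carboxylate is easy to generate and alkylate, which reduces the building block to a commercial toluic acid and a primary bromide. The forward step needs two equivalents of strong base, lateral rather than ring deprotonation, and a single alkylation.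

## Other disconnections considered

**Alternative 1:** The cut removes two C–C bonds of a resorcylate ring, C1–C6 and C2–C3 in the ring B count, and leads back to dibenzyl malonate A1 and (E)-non-3-en-2-one A2. In the forward sense the sodium enolate of A1 would add to the β-carbon of A2, and the methyl ketone enolate so formed would close the ring on one ester in a 6-exo-trig Dieckmann-type acylation with loss of a benzyloxy group. The product would be racemic benzyl trans-2-hydroxy-4-oxo-6-pentylcyclohex-2-ene-1-carboxylate A3, whose stereocentres vanish on aromatisation to benzyl 2,4-dihydroxy-6-pentylbenzoate A4.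
- In favour: ring, carboxyl, pentyl chain and both oxygens arise from cheap acyclic materials without a noble metal. The substitution pattern is fixed by construction and not by a selectivity argument; on this point the alternative is better than the chosen plan. The annulation is as dependable mechanistically as any step of the chosen route (equal).
- Against: A4 has two free hydroxyls. The target needs the chelated ortho hydroxyl methylated while the more reactive para oxygen stays free (ring A) or is acylated (ring B), which is the reverse of the innate reactivity order. Each ring would need a protect–methylate–deprotect sequence, and the two carboxyl groups would need orthogonal protection. The hindered acylation that makes the depside remains unchanged (equal), and aromatisation with halogen risks ring halogenation.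
- Step economy: the chosen plan buys the methyl ether in the starting material and needs six steps; this alternative would be expected to need roughly twice as many.

**Alternative 2:** The cut is the C1(A)–C2(A) bond; ring A is unfolded to a 3,5,7-trioxododecanoyl chain already esterified to the ring B phenol, benzyl 2-methoxy-6-pentyl-4-[(3,5,7-trioxododecanoyl)oxy]benzoate A5. In the forward sense mild amine base and then acid would bring C2 of the chain onto the C7 ketone in an intramolecular aldol reaction; dehydration and enolisation would give benzyl 4-[(2,4-dihydroxy-6-pentylbenzoyl)oxy]-2-methoxy-6-pentylbenzoate A6.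
- In favour: the plan is biomimetic. The depside ester would be made as the ester of an aliphatic β-keto acid, so a di-ortho-substituted aromatic carbonyl never has to be attacked; here the alternative is better than step 4 of the chosen plan. The benzyl ester would leave by neutral hydrogenolysis, which is milder than acidolysis (also better).
- Against: A6 has a free hydroxyl on C6(A) where the target has a methyl ether. Methylating this chelated, hindered hydroxyl while the more acidic C4(A) hydroxyl stays free requires protection and deprotection, and basic methylation endangers the aryl ester. A5 is a sensitive polyketone that could also close through oxygen to a pyranone with expulsion of the ring B phenoxide, or through Claisen-type C-acylation. A5 itself needs several steps.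
- Comparison: both plans avoid carrying a pre-formed oxygenated ring A acid. The chosen plan does so with one late oxidation and no correction of the oxygen pattern, and is the shorter by several steps.

**Alternative 3:** The cut is the O–C4(B) aryl–oxygen bond, not the acyl–oxygen bond. In the forward sense 2-methoxy-4-(methoxymethoxy)-6-pentylbenzoic acid A7 and [4-(tert-butoxycarbonyl)-3-methoxy-5-pentylphenyl]boronic acid A8 would couple under Cu(OTf)2, urea and air: aryl transfer from boron to divalent copper, carboxylate binding, oxidation to trivalent copper and C–O reductive elimination. The product would be tert-butyl 2-methoxy-4-{[2-methoxy-4-(methoxymethoxy)-6-pentylbenzoyl]oxy}-6-pentylbenzoate A9.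
- In favour: the carboxylate oxygen is the nucleophile, so steric shielding of the carbonyl carbon matters little; on this point the alternative is better than the acyl chloride route. A8 would come from 7 without the oxidation stage (equal or slightly better on the ring B side). One acid treatment would remove the methoxymethyl and tert-butyl groups together (equal, one step).
- Against: A7 must already carry the C4(A) oxygen in protected form beside a free acid. That brings back an extra protecting group and a second carboxyl protection orthogonal to acid-labile groups, several steps in all. The copper coupling can also lose A8 by protodeboronation or oxidative hydroxylation and usually needs an excess of one partner.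
- Comparison: both plans rely on the same sterically governed borylation. The chosen plan uses it twice and needs no phenol protection at all, so it is the shorter.

Key step: step 5

## Route

Step 1
Reactants: 1 2-methoxy-6-methylbenzoic acid; 2 1-bromobutane
Product: 4 2-methoxy-6-pentylbenzoic acid, via dilithio dianion 3 (not isolated)
Conditions: LiN(i-Pr)2 (2.2 equiv), THF, −78 → 0 °C; then 2 (1.1 equiv), −78 °C → rt; aq. HCl
Reagents that add atoms: none
Why: Two equivalents of amide base should give first the carboxylate and then, by carboxylate-assisted lateral lithiation, the benzylic carbanion 3, the most stabilised anion available. The primary bromide 2 is then attacked in an SN2 alkylation (lateral metalation–alkylation of an ortho-toluate dianion); the carboxylate oxygen is too poor a nucleophile to compete at low temperature.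

Step 2
Reactants: 4 2-methoxy-6-pentylbenzoic acid
Product: 5 tert-butyl 2-methoxy-6-pentylbenzoate
Conditions: Cl3CC(=NH)Ot-Bu (2 equiv), BF3·OEt2 (cat.), CH2Cl2/cyclohexane, rt
Reagents that add atoms: tert-butyl 2,2,2-trichloroacetimidate, CC(C)(C)OC(=N)C(Cl)(Cl)Cl
Why: The protonated imidate transfers its tert-butyl group to the carboxylate oxygen through a tert-butyl cation ion pair (imidate O-alkylation), so the carbonyl carbon shielded by methoxy and pentyl is never attacked; the neutral amide by-product is filtered off.

Step 3
Reactants: 5 tert-butyl 2-methoxy-6-pentylbenzoate; 6 bis(pinacolato)diboron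
Product: 8 tert-butyl 4-hydroxy-2-methoxy-6-pentylbenzoate, via aryl pinacol boronate 7 (not isolated)
Conditions: [Ir(OMe)(cod)]2 (1.5 mol %), 4,4'-di-tert-butyl-2,2'-bipyridine (3 mol %), 6 (1.0 equiv), THF, 80 °C; evaporate; then Oxone (2KHSO5·KHSO4·K2SO4), acetone/H2O, rt; aq. NaHSO3
Reagents that add atoms: potassium peroxymonosulfate (active component of Oxone), [K+].[O-]S(=O)(=O)OO
Why: Sterically controlled iridium-catalysed C–H borylation: of the three ring hydrogens of 5 only the one at C4, para to the ester, has no ortho substituent, so the trisboryl iridium complex should borylate there to give 7. KHSO5 then turns the C–B bond into C–O by aryl migration from boron to oxygen, under weakly acidic aqueous conditions that leave the tert-butyl ester alone.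

Step 4
Reactants: 4 2-methoxy-6-pentylbenzoic acid; 8 tert-butyl 4-hydroxy-2-methoxy-6-pentylbenzoate
Product: 10 tert-butyl 2-methoxy-4-[(2-methoxy-6-pentylbenzoyl)oxy]-6-pentylbenzoate, via 2-methoxy-6-pentylbenzoyl chloride 9 (not isolated)
Conditions: 4 (1.2 equiv), (COCl)2, DMF (cat.), CH2Cl2, 0 °C → rt; evaporate; then 8, Et3N (2 equiv), DMAP (0.2 equiv), CH2Cl2, 0 → 40 °C
Reagents that add atoms: none
Why: (COCl)2 with catalytic DMF forms the acid chloride 9 through the chloroiminium reagent; 9 has no alpha hydrogen and so no ketene pathway. It acylates the unhindered, fairly acidic phenol of 8 under DMAP nucleophilic catalysis (acyl substitution via the N-acylpyridinium ion), and the tert-butyl ester of 8 is inert to amine base.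

Step 5
Reactants: 10 tert-butyl 2-methoxy-4-[(2-methoxy-6-pentylbenzoyl)oxy]-6-pentylbenzoate; 6 bis(pinacolato)diboron
Product: 12 tert-butyl 4-[(4-hydroxy-2-methoxy-6-pentylbenzoyl)oxy]-2-methoxy-6-pentylbenzoate, via ring A pinacol boronate 11 (not isolated)
Conditions: [Ir(OMe)(cod)]2 (2.5 mol %), 4,4'-di-tert-butyl-2,2'-bipyridine (5 mol %), 6 (1.0 equiv), THF, 80 °C; evaporate; then Oxone (2KHSO5·KHSO4·K2SO4), acetone/H2O, 0 °C → rt, short contact; aq. NaHSO3
Reagents that add atoms: potassium peroxymonosulfate (active component of Oxone), [K+].[O-]S(=O)(=O)OO
Why: [Ir(OMe)(cod)]2, the bipyridine ligand and 6 should generate the trivalent iridium trisboryl complex, which adds an arene C–H bond by oxidative addition to a pentavalent iridium aryl hydride and releases the aryl boronate by C–B reductive elimination, the boryl ligand being restored from 6. The closest known reaction type is the sterically controlled iridium-catalysed borylation of arenes combined in one flask with peroxymonosulfate oxidation of the aryl boronate to the phenol. No ring is closed and no stereocentre is created. The step needs site selectivity among five aromatic C–H bonds, and the crowded trisboryl complex should discriminate on steric grounds: C4(A)–H alone has hydrogen on both neighbours, C3(A)–H sits beside the pentyl chain, C5(A)–H beside the methoxy group, C3(B)–H and C5(B)–H each lie between two substituents, and the tert-butyl group offers only unreactive sp3 C–H bonds. Chemoselectivity is needed as well, and both esters and the ethers should be inert to the boryl complex, which attacks neither carbonyl group. In the second stage peroxymonosulfate adds to boron of 11, the aryl group migrates from boron to oxygen with loss of sulfate, and water hydrolyses the aryl borate to 12; this brief, weakly acidic oxidation should spare the aryl ester, which alkaline hydrogen peroxide would not. One equivalent of 6, and the blocking of C3(A) and C5(A) by the new boryl group, should prevent a second borylation.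

Step 6
Reactants: 12 tert-butyl 4-[(4-hydroxy-2-methoxy-6-pentylbenzoyl)oxy]-2-methoxy-6-pentylbenzoate
Product: 13 4-O-demethylplanaic acid, 4-[(4-hydroxy-2-methoxy-6-pentylbenzoyl)oxy]-2-methoxy-6-pentylbenzoic acid
Conditions: CF3CO2H/CH2Cl2 (1:4), Et3SiH (3 equiv), 0 °C → rt; evaporate from toluene
Reagents that add atoms: none
Why: Acid-catalysed alkyl–oxygen cleavage of the tert-butyl ester (unimolecular loss of the tert-butyl cation), helped by relief of strain at the di-ortho-substituted carboxyl; Et3SiH reduces the cation to isobutane so that it cannot alkylate the phenolic ring A. The depside ester could only be cleaved by a nucleophile at its hindered carbonyl and should survive anhydrous acid at or below room temperature, where protodecarboxylation is also slow.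

## Compound list

1 | 2-methoxy-6-methylbenzoic acid | Cc1cccc(OC)c1C(=O)O | starting material
2 | 1-bromobutane | CCCCBr | starting material
3 | lithium 2-(lithiomethyl)-6-methoxybenzoate (dilithio dianion) | [Li]Cc1cccc(OC)c1C(=O)O[Li] | intermediate
4 | 2-methoxy-6-pentylbenzoic acid | CCCCCc1cccc(OC)c1C(=O)O | intermediate
5 | tert-butyl 2-methoxy-6-pentylbenzoate | CCCCCc1cccc(OC)c1C(=O)OC(C)(C)C | intermediate
6 | bis(pinacolato)diboron | CC1(C)OB(OC1(C)C)B1OC(C)(C)C(C)(C)O1 | starting material
7 | tert-butyl 2-methoxy-6-pentyl-4-(4,4,5,5-tetramethyl-1,3,2-dioxaborolan-2-yl)benzoate | CCCCCc1cc(B2OC(C)(C)C(C)(C)O2)cc(OC)c1C(=O)OC(C)(C)C | intermediate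
8 | tert-butyl 4-hydroxy-2-methoxy-6-pentylbenzoate | CCCCCc1cc(O)cc(OC)c1C(=O)OC(C)(C)C | intermediate
9 | 2-methoxy-6-pentylbenzoyl chloride | CCCCCc1cccc(OC)c1C(=O)Cl | intermediate
10 | tert-butyl 2-methoxy-4-[(2-methoxy-6-pentylbenzoyl)oxy]-6-pentylbenzoate | CCCCCc1cccc(OC)c1C(=O)Oc1cc(OC)c(C(=O)OC(C)(C)C)c(CCCCC)c1 | intermediate
11 | tert-butyl 2-methoxy-4-{[2-methoxy-6-pentyl-4-(4,4,5,5-tetramethyl-1,3,2-dioxaborolan-2-yl)benzoyl]oxy}-6-pentylbenzoate | CCCCCc1cc(B2OC(C)(C)C(C)(C)O2)cc(OC)c1C(=O)Oc1cc(OC)c(C(=O)OC(C)(C)C)c(CCCCC)c1 | intermediate
12 | tert-butyl 4-[(4-hydroxy-2-methoxy-6-pentylbenzoyl)oxy]-2-methoxy-6-pentylbenzoate | CCCCCc1cc(O)cc(OC)c1C(=O)Oc1cc(OC)c(C(=O)OC(C)(C)C)c(CCCCC)c1 | intermediate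
13 | 4-O-demethylplanaic acid, 4-[(4-hydroxy-2-methoxy-6-pentylbenzoyl)oxy]-2-methoxy-6-pentylbenzoic acid | CCCCCc1cc(OC(=O)c2c(CCCCC)cc(O)cc2OC)cc(OC)c1C(=O)O | target

## Step count and risks

Total step count: 6. Longest linear sequence: 6 steps (1 → 4 → 5 → 8 → 10 → 12 → 13); acid 4 enters twice, in steps 2 and 4.

Least certain steps:

**Step 5 (key step).** The most likely failure is erosion of site selectivity through competing borylation at C5(A), ortho to the small methoxy group, or sluggish turnover on a substrate of this size; either would leave phenols that are hard to separate. A lesser risk is slow cleavage of the aryl ester if the oxidative stage is prolonged. The fallback sets out from 8 and comes back at 12; it carries the C4(A) oxygen in from the monomer instead of adding it last: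
- 8 is benzylated (BnBr, K2CO3, DMF) to tert-butyl 4-(benzyloxy)-2-methoxy-6-pentylbenzoate F1.
- CF3CO2H in CH2Cl2 at 0 °C removes the tert-butyl group to give 4-(benzyloxy)-2-methoxy-6-pentylbenzoic acid F2.
- (COCl)2 with catalytic DMF converts it into 4-(benzyloxy)-2-methoxy-6-pentylbenzoyl chloride F3, which acylates a second portion of 8 (Et3N, DMAP) to tert-butyl 4-{[4-(benzyloxy)-2-methoxy-6-pentylbenzoyl]oxy}-2-methoxy-6-pentylbenzoate F4.
- Hydrogenolysis (H2, Pd/C, ethyl acetate) gives 12.

This costs about two more steps but uses only ether formation, acylation and hydrogenolysis.

**Step 4.** Acyl transfer at a carbonyl shielded by two ortho groups may be slow, so that hydrolysis of the acid chloride by adventitious water or anhydride formation outruns esterification. The fallback sets out from 4 and 7 and comes back at 10; it builds the same ester from the other side, through the aryl–oxygen bond. The borylation of step 3 is stopped before the oxidation and 7 is isolated. NaIO4 and NH4OAc in aqueous acetone cleave the pinacol ester to [4-(tert-butoxycarbonyl)-3-methoxy-5-pentylphenyl]boronic acid F5 (the same compound as A8). 4 and F5 are then joined by oxidative copper O-arylation (Cu(OTf)2, urea, ethyl acetate, air, 60 °C) to give 10; the carboxylate oxygen is the nucleophile there, so hindrance at the carbonyl carbon should matter little.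

**Step 6.** Incomplete trapping of the tert-butyl cation would lead to C-alkylation of the phenolic ring A, and a prolonged or warm acid treatment to protodecarboxylation of the liberated electron-rich acid. The fallback sets out from 12 and comes back at 13. Me3SiOTf and 2,6-lutidine in CH2Cl2 at 0 °C exchange the tert-butyl group for silicon with loss of isobutene under buffered, non-protic conditions. The product is trimethylsilyl 2-methoxy-4-({2-methoxy-6-pentyl-4-[(trimethylsilyl)oxy]benzoyl}oxy)-6-pentylbenzoate F6, and brief stirring with aqueous pH 5 buffer in THF removes both silyl groups to give 13.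

**Step 1.** Lateral deprotonation may be incomplete, ring metalation next to the methoxy group may compete, and a second alkylation at the benzylic carbon is possible. The fallback sets out from 1 and comes back at 5. 1 is first converted with the imidate of step 2 into tert-butyl 2-methoxy-6-methylbenzoate F7. Its benzylic mono-anion (LiN(i-Pr)2, 1.1 equiv, THF, −78 °C) is alkylated with 2 to give 5 directly. The portion of 4 needed for step 4 is then obtained from 5 with CF3CO2H in CH2Cl2.

## Further compounds

F1 | step 5 | tert-butyl 4-(benzyloxy)-2-methoxy-6-pentylbenzoate | CCCCCc1cc(OCc2ccccc2)cc(OC)c1C(=O)OC(C)(C)C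
F2 | step 5 | 4-(benzyloxy)-2-methoxy-6-pentylbenzoic acid | CCCCCc1cc(OCc2ccccc2)cc(OC)c1C(=O)O
F3 | step 5 | 4-(benzyloxy)-2-methoxy-6-pentylbenzoyl chloride | CCCCCc1cc(OCc2ccccc2)cc(OC)c1C(=O)Cl
F4 | step 5 | tert-butyl 4-{[4-(benzyloxy)-2-methoxy-6-pentylbenzoyl]oxy}-2-methoxy-6-pentylbenzoate | CCCCCc1cc(OCc2ccccc2)cc(OC)c1C(=O)Oc1cc(OC)c(C(=O)OC(C)(C)C)c(CCCCC)c1
F5 | step 4 | [4-(tert-butoxycarbonyl)-3-methoxy-5-pentylphenyl]boronic acid | CCCCCc1cc(B(O)O)cc(OC)c1C(=O)OC(C)(C)C
F6 | step 6 | trimethylsilyl 2-methoxy-4-({2-methoxy-6-pentyl-4-[(trimethylsilyl)oxy]benzoyl}oxy)-6-pentylbenzoate | CCCCCc1cc(O[Si](C)(C)C)cc(OC)c1C(=O)Oc1cc(OC)c(C(=O)O[Si](C)(C)C)c(CCCCC)c1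
F7 | step 1 | tert-butyl 2-methoxy-6-methylbenzoate | Cc1cccc(OC)c1C(=O)OC(C)(C)C
A1 | alternative 1 | dibenzyl malonate | O=C(CC(=O)OCc1ccccc1)OCc1ccccc1
A2 | alternative 1 | (E)-non-3-en-2-one | CCCCC/C=C/C(C)=O
A3 | alternative 1 | benzyl trans-2-hydroxy-4-oxo-6-pentylcyclohex-2-ene-1-carboxylate (racemic, one enantiomer drawn) | CCCCC[C@@H]1CC(=O)C=C(O)[C@H]1C(=O)OCc1ccccc1
A4 | alternative 1 | benzyl 2,4-dihydroxy-6-pentylbenzoate | CCCCCc1cc(O)cc(O)c1C(=O)OCc1ccccc1
A5 | alternative 2 | benzyl 2-methoxy-6-pentyl-4-[(3,5,7-trioxododecanoyl)oxy]benzoate | CCCCCC(=O)CC(=O)CC(=O)CC(=O)Oc1cc(OC)c(C(=O)OCc2ccccc2)c(CCCCC)c1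
A6 | alternative 2 | benzyl 4-[(2,4-dihydroxy-6-pentylbenzoyl)oxy]-2-methoxy-6-pentylbenzoate | CCCCCc1cc(O)cc(O)c1C(=O)Oc1cc(OC)c(C(=O)OCc2ccccc2)c(CCCCC)c1
A7 | alternative 3 | 2-methoxy-4-(methoxymethoxy)-6-pentylbenzoic acid | CCCCCc1cc(OCOC)cc(OC)c1C(=O)O
A8 | alternative 3 | [4-(tert-butoxycarbonyl)-3-methoxy-5-pentylphenyl]boronic acid | CCCCCc1cc(B(O)O)cc(OC)c1C(=O)OC(C)(C)C
A9 | alternative 3 | tert-butyl 2-methoxy-4-{[2-methoxy-4-(methoxymethoxy)-6-pentylbenzoyl]oxy}-6-pentylbenzoate | CCCCCc1cc(OCOC)cc(OC)c1C(=O)Oc1cc(OC)c(C(=O)OC(C)(C)C)c(CCCCC)c1
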